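## Retrosynthetic overview

1. Target 16 ⇐ 15 by hydrogenolysis of two para-O-benzyl ethers; these are present only to force rings A and B to close through the oxygens ortho to the acyl groups.
2. Benzofuran ring C (formed last) ⇐ gem-dibromoalkene 12 + isovalerylphloroglucinol 3 by an O-first annulation (para-phenoxide adds to the derived bromoalkyne, then Pd C–H closure), so its ring oxygen is para to the acyl group by construction.
3. 12 ⇐ aldehyde 11 ⇐ key cascade: iminium-catalysed asymmetric Friedel–Crafts addition of 4 to keto-enal 9 (sets C3), then double ketalization that closes both spiroketal rings together and sets the spiro centre.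
4. 9 ⇐ singlet-oxygen opening of 2-benzylfuran 6 ⇐ Friedel–Crafts furfurylation of 4; 4 ⇐ 3 ⇐ phloroglucinol + isovaleryl chloride.
5. Ring order: furan (sacrificial, opened) → dihydrobenzofuran rings A and B of the spiroketal in one operation → benzofuran ring C.

Assumption: the SMILES is read as 2R at the spiro carbon and 3S at the adjacent methine (side chain cis to the oxygen of the CH2-bearing ring); isovalerylphloroglucinol is made rather than bought.

## Route

Step 1
Reactants: 1 phloroglucinol; 2 isovaleryl chloride (3-methylbutanoyl chloride)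
Product: 3 1-(2,4,6-trihydroxyphenyl)-3-methylbutan-1-one (isovalerylphloroglucinol)
Conditions: AlCl3 (3.5 equiv), PhNO2–CH2Cl2, 0 °C → rt; aq. HCl work-up
Reagents that add atoms: none
Why: Friedel–Crafts C-acylation of the symmetric triphenol, where the first acyl group deactivates the ring so mono-acylation dominates.

Step 2
Reactants: 3 isovalerylphloroglucinol
Product: 4 1-[4-(benzyloxy)-2,6-dihydroxyphenyl]-3-methylbutan-1-one
Conditions: BnBr (1.0 equiv), KHCO3 (1.1 equiv), DMF, rt
Reagents that add atoms: benzyl bromide, BrCc1ccccc1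
Why: Williamson O-alkylation in which bicarbonate ionises only the para-OH (most acidic, not chelated to the ketone), giving the symmetric para-benzyl ether that later leaves only ortho-to-acyl oxygens free next to a new C-substituent.

Step 3
Reactants: 4 para-O-benzyl isovalerylphloroglucinol; 5 furfuryl alcohol
Product: 6 1-[4-(benzyloxy)-3-(furan-2-ylmethyl)-2,6-dihydroxyphenyl]-3-methylbutan-1-one
Conditions: 5 added slowly to 4 (2.5 equiv), Bi(OTf)3 (2 mol %), HFIP–CH2Cl2, 0 °C
Reagents that add atoms: none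
Why: dehydrative Friedel–Crafts alkylation by the furfuryl cation at one of the two equivalent nucleophilic ring CH positions of 4, with excess arene and slow addition suppressing furan oligomerisation.

Step 4
Reactants: 6 2-benzylfuran
Product: 9 (E)-5-[6-(benzyloxy)-2,4-dihydroxy-3-(3-methylbutanoyl)phenyl]-4-oxopent-2-enal, via furan endoperoxide 7 (not isolated), via Z-keto-enal 8 (not isolated)
Conditions: O2, TPP (cat.), visible light, CH2Cl2, −78 °C; Me2S, −78 °C → rt; pyridine (0.1 equiv), rt
Reagents that add atoms: dioxygen (as singlet oxygen), O=O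
Why: [4+2] cycloaddition of singlet oxygen to the furan and reductive opening of the endoperoxide give the cis-4-oxo-enal, which base isomerises to the E isomer; 9 equilibrates with cyclic hemiketal/lactol tautomers that all feed the same iminium ion in step 5.

Step 5
Reactants: 9 (E)-keto-enal; 4 para-O-benzyl isovalerylphloroglucinol
Product: 11 2-[(2R,3S)-4,4'-bis(benzyloxy)-6,6'-dihydroxy-7,7'-bis(3-methylbutanoyl)-3H,3'H-2,2'-spirobi[1-benzofuran]-3-yl]acetaldehyde, via open-chain keto-aldehyde 10 (not isolated)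
Conditions: 4 (1.3 equiv), (2R,5R)-5-benzyl-2-tert-butyl-3-methylimidazolidin-4-one·TFA (20 mol %), CH2Cl2–i-PrOH, −40 °C; then CSA (10 mol %), 4 Å MS, −20 → 0 °C
Reagents that add atoms: none
Why: Proposed new method: the secondary amine condenses only with the aldehyde, so the iminium ion directs the ring carbon of 4 to the carbon β to CHO (α to the ketone) and the (2R,5R) catalyst, the mirror image of the one that gives R adducts from simple E-enals, shields one face to set 3S (closest known type: imidazolidinone-catalysed Friedel–Crafts alkylation of electron-rich arenes with β-acyl enals); acid then ionises the tertiary hemiketal at the ketone and the single free flanking OH of each aryl ring (the para oxygen is benzylated) closes both dihydrobenzofuran rings (closest known type: acid spiroketalization of bis(2-hydroxybenzyl) ketones), the reversible ring closure letting the spiro centre settle as 2R with the C3 side chain cis to the smaller ring-A oxygen.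

Step 6
Reactants: 11 spiroketal aldehyde
Product: 12 1,1'-[(2R,3S)-4,4'-bis(benzyloxy)-3-(3,3-dibromoprop-2-en-1-yl)-6,6'-dihydroxy-3H,3'H-2,2'-spirobi[1-benzofuran]-7,7'-diyl]bis(3-methylbutan-1-one)
Conditions: CBr4 (2 equiv), PPh3 (4 equiv), Et3N (2 equiv), CH2Cl2, 0 °C
Reagents that add atoms: carbon tetrabromide, BrC(Br)(Br)Br
Why: Ramirez/Corey–Fuchs dibromo-olefination (Wittig type) is selective for the aldehyde over the hindered chelated aryl ketones and supplies the one missing carbon; C3 is not enolisable once C2 is a ketal, so no stereocentre is touched.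

Step 7
Reactants: 12 gem-dibromoalkene; 3 isovalerylphloroglucinol
Product: 15 1-[(2R,3S)-4,4'-bis(benzyloxy)-3-{[4,6-dihydroxy-5-(3-methylbutanoyl)-1-benzofuran-2-yl]methyl}-6,6'-dihydroxy-7'-(3-methylbutanoyl)-3H,3'H-2,2'-spirobi[1-benzofuran]-7-yl]-3-methylbutan-1-one, via bromoalkyne 13 (not isolated), via Z-bromovinyl aryl ether 14 (not isolated)
Conditions: 3 (3 equiv), Cs2CO3 (2.5 equiv), DMSO, 110 °C; then Pd(OAc)2 (10 mol %), PCy3·HBF4 (20 mol %), CsOPiv (30 mol %), 120 °C
Reagents that add atoms: none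
Why: Proposed new method: base dehydrobrominates the gem-dibromoalkene to the 1-bromoalkyne, the para-phenoxide of 3 (the only OH ionised with substoichiometric base; the ortho OH groups are chelated) adds anti to the carbon remote from bromine to give the Z-2-bromovinyl aryl ether, and Pd(0) oxidative addition followed by concerted metalation–deprotonation closes onto either of the two equivalent ortho carbons, so the benzofuran oxygen is para to the acyl group by construction (closest known type: one-pot 2-substituted benzofuran synthesis from phenols and 1-bromoalkynes, and base-mediated conversion of gem-dibromoalkenes to bromoalkynes).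

Step 8
Reactants: 15 bis(benzyl ether)
Product: 16 1-[(2R,3S)-3-{[4,6-dihydroxy-5-(3-methylbutanoyl)-1-benzofuran-2-yl]methyl}-4,4',6,6'-tetrahydroxy-7'-(3-methylbutanoyl)-3H,3'H-2,2'-spirobi[1-benzofuran]-7-yl]-3-methylbutan-1-one (CNP0169640.1)
Conditions: H2 (1 atm), 10 % Pd/C, EtOAc, rt, stopped at full debenzylation
Reagents that add atoms: none
Why: hydrogenolysis of the two aryl benzyl ethers under neutral conditions, which leaves the chelated aryl ketones and the benzofuran intact and avoids the acid that could reopen the spiroketal and scramble its regiochemistry or stereochemistry.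

## Compound list

1 | phloroglucinol | Oc1cc(O)cc(O)c1 | starting material
2 | isovaleryl chloride | CC(C)CC(Cl)=O | starting material
3 | 1-(2,4,6-trihydroxyphenyl)-3-methylbutan-1-one | CC(C)CC(=O)c1c(O)cc(O)cc1O | intermediate
4 | 1-[4-(benzyloxy)-2,6-dihydroxyphenyl]-3-methylbutan-1-one | CC(C)CC(=O)c1c(O)cc(OCc2ccccc2)cc1O | intermediate
5 | furfuryl alcohol | OCc1ccco1 | starting material
6 | 1-[4-(benzyloxy)-3-(furan-2-ylmethyl)-2,6-dihydroxyphenyl]-3-methylbutan-1-one | CC(C)CC(=O)c1c(O)cc(OCc2ccccc2)c(Cc2ccco2)c1O | intermediate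
7 | furan endoperoxide of 6 (2,3,7-trioxabicyclo[2.2.1]hept-5-ene carrying the arylmethyl group at the bridgehead; not isolated) | CC(C)CC(=O)c1c(O)cc(OCc2ccccc2)c(CC23OOC(C=C2)O3)c1O | intermediate
8 | (Z)-5-[6-(benzyloxy)-2,4-dihydroxy-3-(3-methylbutanoyl)phenyl]-4-oxopent-2-enal (not isolated) | CC(C)CC(=O)c1c(O)cc(OCc2ccccc2)c(CC(=O)/C=C\C=O)c1O | intermediate
9 | (E)-5-[6-(benzyloxy)-2,4-dihydroxy-3-(3-methylbutanoyl)phenyl]-4-oxopent-2-enal | CC(C)CC(=O)c1c(O)cc(OCc2ccccc2)c(CC(=O)/C=C/C=O)c1O | intermediate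
10 | (3S)-3,5-bis[6-(benzyloxy)-2,4-dihydroxy-3-(3-methylbutanoyl)phenyl]-4-oxopentanal (not isolated) | CC(C)CC(=O)c1c(O)cc(OCc2ccccc2)c(CC(=O)[C@@H](CC=O)c2c(O)c(C(=O)CC(C)C)c(O)cc2OCc2ccccc2)c1O | intermediate
11 | 2-[(2R,3S)-4,4'-bis(benzyloxy)-6,6'-dihydroxy-7,7'-bis(3-methylbutanoyl)-3H,3'H-2,2'-spirobi[1-benzofuran]-3-yl]acetaldehyde | CC(C)CC(=O)c1c(O)cc(OCc3ccccc3)c2c1O[C@]1(C2)Oc2c(C(=O)CC(C)C)c(O)cc(OCc3ccccc3)c2[C@@H]1CC=O | intermediate
12 | (2R,3S)-3-(3,3-dibromoprop-2-en-1-yl) analogue of 11 (gem-dibromoalkene) | CC(C)CC(=O)c1c(O)cc(OCc3ccccc3)c2c1O[C@]1(C2)Oc2c(C(=O)CC(C)C)c(O)cc(OCc3ccccc3)c2[C@@H]1CC=C(Br)Br | intermediate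
13 | (2R,3S)-3-(3-bromoprop-2-yn-1-yl) analogue (bromoalkyne; not isolated) | CC(C)CC(=O)c1c(O)cc(OCc3ccccc3)c2c1O[C@]1(C2)Oc2c(C(=O)CC(C)C)c(O)cc(OCc3ccccc3)c2[C@@H]1CC#CBr | intermediate
14 | (2R,3S)-3-{(2Z)-3-bromo-2-[3,5-dihydroxy-4-(3-methylbutanoyl)phenoxy]prop-2-en-1-yl} analogue (not isolated) | CC(C)CC(=O)c1c(O)cc(OCc3ccccc3)c2c1O[C@]1(C2)Oc2c(C(=O)CC(C)C)c(O)cc(OCc3ccccc3)c2[C@@H]1C/C(Oc1cc(O)c(C(=O)CC(C)C)c(O)c1)=C/Br | intermediate
15 | 4,4'-di-O-benzyl ether of the target, (2R,3S) | CC(C)CC(=O)c1c(O)cc(OCc3ccccc3)c2c1O[C@]1(C2)Oc2c(C(=O)CC(C)C)c(O)cc(OCc3ccccc3)c2[C@@H]1Cc1cc2c(O)c(C(=O)CC(C)C)c(O)cc2o1 | intermediate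
16 | CNP0169640.1, (2R,3S) | CC(C)CC(=O)c1c(O)cc(O)c2c1O[C@]1(C2)Oc2c(C(=O)CC(C)C)c(O)cc(O)c2[C@@H]1Cc1cc2c(O)c(C(=O)CC(C)C)c(O)cc2o1 | target

## Count and risks

Total steps: 8. Longest linear sequence: 8 steps (1 → 3 → 4 → 6 → 9 → 11 → 12 → 15 → 16); 3 and 4 each re-enter once as the second component.

The step most likely to fail is step 5. The racemic background addition, intramolecular oxa-Michael addition of the ring-A phenol, E1 loss to a benzofuran, and capture of the C2 oxocarbenium by the pendant aldehyde (a bridged bis-acetal) all compete with the cascade. The fallback sets out from 9 (with 4) and returns at 12. Only the iminium Friedel–Crafts stage is run, and CBr4/PPh3/Et3N is added to the cold crude adduct 10 before any strong acid, giving (3S)-1,3-bis[6-(benzyloxy)-2,4-dihydroxy-3-(3-methylbutanoyl)phenyl]-6,6-dibromohex-5-en-2-one F1. With the aldehyde gone, both rings are closed under thermodynamic control (TsOH cat., 4 Å MS, toluene, rt) to reach 12, so the order of olefination and ring formation is reversed.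

Second is step 7. Dehydrobromination of an alkyl-substituted gem-dibromoalkene with carbonate may be slow, the other phenoxides may add to the bromoalkyne, and the hot basic medium may stress the ketal. The fallback sets out from 11 and returns at 15 by a carbon-first route. Ohira–Bestmann homologation (dimethyl (1-diazo-2-oxopropyl)phosphonate, K2CO3, MeOH) gives the (2R,3S)-3-(prop-2-yn-1-yl) spiroketal F2. Separately, 3 is mono-iodinated (NIS, MeCN, 0 °C) to 1-(2,4,6-trihydroxy-3-iodophenyl)-3-methylbutan-1-one F3. Sonogashira coupling (PdCl2(PPh3)2, CuI, Et3N, DMF, 50 °C) gives the ortho-alkynylphenol F4, which closes 5-endo-dig in the same pot through the more acidic para-phenoxide to 15. This fallback relies on para-over-ortho phenoxide preference rather than on construction, so the regiochemistry of 15 would need to be confirmed (HMBC).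

Third is step 3, where furfuryl alcohol can resinify and the product furan can be attacked again. The fallback sets out from 4 and returns at 6 with reversed polarity. Aminomethylation with Eschenmoser's salt gives 1-[4-(benzyloxy)-3-[(dimethylamino)methyl]-2,6-dihydroxyphenyl]-3-methylbutan-1-one F5. Heating F5 in neat furan (sealed tube, 80 °C, after N-methylation with MeI) releases the ortho-quinone methide, which the large excess of furan traps at C2 to give 6 without any furfuryl cation.

## Further compounds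

F1 | step 5 | (3S)-1,3-bis[6-(benzyloxy)-2,4-dihydroxy-3-(3-methylbutanoyl)phenyl]-6,6-dibromohex-5-en-2-one | CC(C)CC(=O)c1c(O)cc(OCc2ccccc2)c(CC(=O)[C@@H](CC=C(Br)Br)c2c(O)c(C(=O)CC(C)C)c(O)cc2OCc2ccccc2)c1O
F2 | step 7 | 1,1'-[(2R,3S)-4,4'-bis(benzyloxy)-6,6'-dihydroxy-3-(prop-2-yn-1-yl)-3H,3'H-2,2'-spirobi[1-benzofuran]-7,7'-diyl]bis(3-methylbutan-1-one) | CC(C)CC(=O)c1c(O)cc(OCc3ccccc3)c2c1O[C@]1(C2)Oc2c(C(=O)CC(C)C)c(O)cc(OCc3ccccc3)c2[C@@H]1CC#C
F3 | step 7 | 1-(2,4,6-trihydroxy-3-iodophenyl)-3-methylbutan-1-one | CC(C)CC(=O)c1c(O)cc(O)c(I)c1O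
F4 | step 7 | (2R,3S)-3-{3-[2,4,6-trihydroxy-3-(3-methylbutanoyl)phenyl]prop-2-yn-1-yl} analogue of F2 (ortho-alkynylphenol) | CC(C)CC(=O)c1c(O)cc(OCc3ccccc3)c2c1O[C@]1(C2)Oc2c(C(=O)CC(C)C)c(O)cc(OCc3ccccc3)c2[C@@H]1CC#Cc1c(O)cc(O)c(C(=O)CC(C)C)c1O
F5 | step 3 | 1-[4-(benzyloxy)-3-[(dimethylamino)methyl]-2,6-dihydroxyphenyl]-3-methylbutan-1-one | CC(C)CC(=O)c1c(O)cc(OCc2ccccc2)c(CN(C)C)c1O
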